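Wednesday's flask and this one share the held gas level, 200 mM, and differ in charge, 2 M of substrate against 3.0 M, and in time, 8.00 min at the last reading against 10 min, so I asked what Wednesday's plateau is worth in this flask.

in all of them: gas 200 mM (held)
- Wednesday's: substrate 2 M; run made earlier
- flask: substrate 3.0 M; time 10 min

Wednesday's run (percent of the substrate charged)

| time / min | target / % | substrate / % |
|---|---|---|
| 0.667 | 59.0 | 32.4 |
| 1.33 | 79.9 | 10.5 |
| 2.50 | 88.1 | 2.4 |
| 4.00 | 90.3 | 0.2 |
| 8.00 | 90.5 | 0 |

(each reading ± 1 percentage point)

- the analysis behind the earlier runs scatters by 1 percentage point, standard deviation
- at the start none of the gas is in solution

- violet: doubling the transfer coefficient of the gas, all else as stated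
- green: doubling the saturation concentration of gas, all else as stated

- the target standing at 10 min, as a percentage of the substrate charged
- the change that raises the amount of target at 10 min, in percent of the substrate charged most ("none" if none brings more than 2 percentage points) (violet / green / none)
- amount of target at 10 min, in percent of the substrate charged, after green

1. In Wednesday's run the substrate gave a decay constant of 1.69 /min up to 0.667 min and 1.70 /min over the next interval, which reads as pseudo-first-order decay with no visible lag of gas. If this flask keeps that constant, 10 min is 24.4 half-lives, so I treated the target asked for as an end value.

2. I replaced the curve of losses by its mean: the loss ratio, the points of charged substrate not ending as target per point of target at the end, the inverse of a selectivity factor. Wednesday's last reading gives 0.105.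

3. In Wednesday's run that mean predicts 6.19% missing at 0.667 min, but the readings left 8.60% missing. The mean runs short there, early in the run, and the end value is what I needed.

4. Turning the question round, and taking Wednesday's end value as the base for this flask, "none" would require green to leave the target below 92.5%, so the loss ratio would have to stay above 0.0811, a cut smaller than 1.29.

5. I assumed a ratio independent of charge and inverse to gas. That gave 90.5% for this flask, and with the ratio at half, a cut of 2, 95.0% after green. I expected violet to stay under the margin, as Wednesday's two decay constants showed no lag.

6. The forecast stood lower, 86% and 92% after green, holding that “Losses therefore occur mainly at high substrate”.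

7. The flask gave 89.2%, and green was best, gaining 3.9 percentage points against 0.22 points for violet, with 93.1% after green.

    substrate ⇌ other conformer (K = 0.130, k = 0.00460 /s)
    substrate + coupling partner → target (k = 0.130 /M/s)
    coupling partner + other conformer → isomer of the product (k = 0.330 /M/s)
    gas ⇌ coupling partner, rate k4*(csat - [coupling partner]) (kL = 3.90 /s)
    coupling partner → decomposed reagent (k = 0.0260 /s)

In this flask the loss ratio was 0.121, and green brought it to 0.0741, a cut of 1.63; the neighbouring flask with 0.75 M of substrate stood at 0.118. At 1.24 min in this flask, substrate passed into target 5.5 times as fast as into other conformer, counting the forward rate of that reversible step alone, and the isomer of the product stood at 10.8% at 10.0 min.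

The earlier runs and the new flask were computed for substances that don't exist; noise was put on by code.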